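In 6.0 s of stirring you get a limited number of turnovers, so count them before you choose a change.

starting material 2.0 mM; reagent in the second phase 2.50 equiv; time 6.0 s; volume of the second phase over the first 1.0

    starting material + reagent in the reaction phase → target (k1 = 250 M⁻¹ s⁻¹)
    reagent in the reaction phase ⇌ reagent in the second phase, rate k2*([reagent in the reaction phase] - [reagent in the second phase]/K2) per volume of the first phase (K2 = 0.76, k2 = 0.079 s⁻¹)
    reagent in the reaction phase ⇌ dormant form (K3 = 1.3, k3 = 0.023 s⁻¹)
    reagent in the reaction phase + target → over-reacted product (k4 = 120 M⁻¹ s⁻¹)
    reagent in the reaction phase → decomposed reagent (k5 = 0.31 s⁻¹)

- in the second phase: reagent in the second phase; everything else is in the first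
- charges count per volume of the first phase; a concentration in a rate is the amount of a species over the volume of its own phase; every rate counts per litre of the first phase
- run time (flask): 6.0 s

- amount of target at 6.0 s, in percent of the starting material charged
- the change that raises the amount of target at 6.0 s, in percent of the starting material charged most ("none" if none brings more than 2 percentage points) (Sunday's / Saturday's / none)
- amount of target at 6.0 s, in percent of the starting material charged, after Saturday's

- Sunday's: doubling the transfer coefficient of step 2, all else as stated
- Saturday's: doubling the amount of reagent in the second phase, all else as stated

In the flask, reagent in the reaction phase starts at nothing and is fed from the second phase at 0.520 mM s⁻¹, which is its slope at the start. Decomposition, the way back across, the dormant form and fresh starting material together remove it at 0.912 s⁻¹, so its curve bends at a knee near 1.10 s and heads for a level of 0.570 mM. As the second phase drains, that level sags, by a factor of about 0.732 at mid-run. Multiplying the rate constant of target formation by the sagged level and the time after the knee gives 0.511; call this n, the turnover count, the rate constant of target formation times the time integral of reagent in the reaction phase.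

Starting material falls as exp(−n), leaving 60.0 %. Target is attacked by the same reagent with selectivity factor s = k4/k1 = 0.480, so time drops out: target, as a fraction of the charge, is (exp(−sn) − exp(−n))/(1 − s). That gives 35.1 % on a curve that peaks at n = 1.41, at a height of 50.8 %.

In this reckoning Saturday's doubles the count to 1.02 and gives 48.6 %. Sunday's doubles the feed but also adds to the loss and speeds the sag, giving 0.701 and 42.0 %, so I choose Saturday's, which gives more target.

The forecast gave 38 %, a little above my figure, then 50 % after Saturday's, with the words “Saturday's wins narrowly”. The simulation gives 37.9 %; Saturday's is best, raising target by 12 percentage points to 50.3 %, while Sunday's brings 9.1 points.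

In the flask, the 56 % of starting material left reads as a count of 0.581, which is below the peak count. Target is made 9.94 times as fast as it is used up at 2.51 s, and still 3.08 times as fast at 6.00 s. For the neighbour charged with 0.80 mM, the loss becomes 0.612 s⁻¹, the count 0.271, and target 22.2 %. Its computed result is 24.3 %, with 73.8 % of starting material left.

The rate constants were drawn at random within sensible limits; no experiment stands behind them.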